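The constant of the step from target to isomer of the product B belongs to the chemistry and not to the vessel, so it gives your question a fixed point.

    substrate ⇌ other conformer (K1 = 1.9, k1 = 0.084 min⁻¹)
    substrate + reagent ⇌ target (K2 = 34 M⁻¹, k2 = 11 M⁻¹ min⁻¹)
    reagent + other conformer → isomer of the product A (k3 = 2.9 M⁻¹ min⁻¹)
    2 reagent → homo dimer (k4 = 2.3 M⁻¹ min⁻¹)
    target ⇌ isomer of the product B (K5 = 0.47, k5 = 0.060 min⁻¹)

| flask | substrate | reagent | time | remark |
|---|---|---|---|---|
| zeta | 0.10 M | 1.00 equiv (fed, over 2.00 min) | 4.0 min | all but reagent at the start; reagent goes in evenly over 2.00 min, the run ends at 4.0 min |
| eta | 0.10 M (fed, over 2.00 min) | 1.00 equiv | 4.0 min | a stirred flask in which substrate is dosed at a steady rate over 2.00 min without added volume, worked up at 4.0 min |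
| theta | 0.10 M | 1.00 equiv |  | a single well-mixed tank run continuously and read at steady state, 4.0 min in it on average |
| delta | 0.10 M | 1.00 equiv | 4.0 min | a closed flask charged with all of it at once and left for 4.0 min |

1. the set-up with the highest share of target in all that became target or isomer of the product A or isomer of the product B, at the outlet or at the end ("none" if the first two lie within 2 percentage points) (zeta / eta / theta / delta / none)
2. share of target in all that became target or isomer of the product A or isomer of the product B, at the outlet or at the end, zeta
3. share of target in all that became target or isomer of the product A or isomer of the product B, at the outlet or at the end, eta
4. share of target in all that became target or isomer of the product A or isomer of the product B, at the outlet or at the end, theta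
5. share of target in all that became target or isomer of the product A or isomer of the product B, at the outlet or at the end, delta

- two of one species on the left: rate k times its square, two consumed each time
- the stated concentrations are those of everything mixed, before any reaction; amounts are the same in each set-up
- the feed brings no volume worth counting
- run time (zeta): 4.0 min

You want a quick number, and your hunch points at that isomerisation, so I use it as my scale. Take target plus isomer of the product B as one pair. Under thermodynamic control the pair stands at 68.0% target, and that is my zero. The pair relaxes towards it at forward plus back, 0.188 min⁻¹. In delta, target is born at about 1.10 min⁻¹ per fraction of the charge, faster than that relaxation, so I date it from the charging. The pair share, the fraction of the pair still target at the reading, is then 83.1% for delta. In zeta and eta I date target from the middle of the feed, 3.00 min before the reading, and get 86.2% for both, more than in delta. Isomer of the product A stands in the denominator of the asked share and pulls each figure lower. I don't reckon it, so I expect the asked shares below these figures, and my reckoning gives zeta and eta one figure.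

The forecast gives 81.5% for zeta, 82.5% for eta, 77.2% for theta and 79% for delta. Its call is none, since “they lie too close to separate confidently”.

The simulation gives 80.3%, 83.9%, 77.2% and 79.1% in that order, and the best is eta. The gap of 3.6 percentage points between eta and zeta exceeds the margin of 2 points.

In delta the pair reads 84.0% against my 83.1%. Carried to the same flask read at 6.0 min, the pair share gives 78.4%, and that flask reads 77.8%. The pair reads 87.6% in zeta and 87.6% in eta, so their gap lies in isomer of the product A, with more in zeta, 4.05% against 1.64%. The time given is the main reason eta's share stands as high as 83.9%: read at 40.0 min, eta holds 28.4% of isomer of the product A and its share is 13.4%.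

All constants are assumed.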